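Numbering the ring as in the target name (C1 CH–CO2Me, C2 carbinol, C3=C4, C5 ketone), everything rests on cutting the cyclopentenone at C2–C3 and C4–C5, on both sides of the vinylene. In one flask a cis-silylvinyllithium, made from acetylene, adds to the ketone (future C2) of an acyclic keto ester, silicon shifts from carbon to the new alkoxide (Brook rearrangement), and the vinyl anion so relayed acylates the ester (future C5), expelling a chiral alkoxide. The step exploits the 1,3-spacing of C2 and C5 across C1 and the cis placing of the C2 oxygen and the C3=C4 bond. In the precursor C1 is a ketene dithioacetal, a masked CO2Me without acidic C–H.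

Key step: step 5

Assumption: the enantiomer of the 8-phenylmenthyl ester 7 is taken to be the one that shields the Si face of the ketone (ketone held s-cis to the C=C by its S···O contact, aryl group stacked over the acrylate face).

Step 1
Reactants: 1 heptadecanoyl chloride; 2 2,2-dimethyl-1,3-dioxane-4,6-dione
Product: 3 5-(1-hydroxyheptadecylidene)-2,2-dimethyl-1,3-dioxane-4,6-dione
Conditions: pyridine, CH2Cl2, 0 °C to rt; dilute HCl wash
Reagents that add atoms: none
Why: C-acylation of the strongly acidic cyclic malonate by an acid chloride (acylation of an active methylene compound) should give the enolised acyl derivative, the usual acylketene precursor.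

Step 2
Reactants: 3; 4 5-methyl-2-(2-phenylpropan-2-yl)cyclohexan-1-ol, 8-phenylmenthol (enantiomer giving (R)-14 in step 5)
Product: 5 5-methyl-2-(2-phenylpropan-2-yl)cyclohexyl 3-oxononadecanoate
Conditions: toluene, 110 °C
Reagents that add atoms: none
Why: on heating, 3 should lose acetone and CO2 by retro-[4+2] fragmentation to an acylketene, which the hindered alcohol traps as the β-keto ester (acylketene alcoholysis), installing the chiral alkoxy group that later leaves.

Step 3
Reactants: 5; 6 carbon disulfide
Product: 7 5-methyl-2-(2-phenylpropan-2-yl)cyclohexyl 2-[bis(methylsulfanyl)methylidene]-3-oxononadecanoate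
Conditions: K2CO3, DMF, 0 °C; then MeI (2 equiv), rt
Reagents that add atoms: iodomethane, CI
Why: the active methylene adds to CS2 and the dithiolate is S-methylated twice (α-oxo ketene dithioacetal synthesis), which makes C1 sp2, removes the acidic hydrogen between the carbonyls and stores the future ester carbon at the carboxyl oxidation level.

Step 4
Reactants: 8 acetylene; 9 trimethyl(tributylstannyl)silane
Product: 10 tributyl[(Z)-2-(trimethylsilyl)ethenyl]stannane
Conditions: Pd(PPh3)4 (cat.), acetylene (1 atm), THF, 60 °C
Reagents that add atoms: none
Why: silylstannation of an alkyne catalysed by zerovalent palladium (oxidative addition of Si–Sn, syn insertion, reductive elimination) delivers both metals to the same face, so acetylene should give only the cis-1-silyl-2-stannylethene.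

Step 5
Reactants: 10 tributyl[(Z)-2-(trimethylsilyl)ethenyl]stannane; 7 the keto ester ketene dithioacetal
Product: 14 (4R)-5-[bis(methylsulfanyl)methylidene]-4-hexadecyl-4-[(trimethylsilyl)oxy]cyclopent-2-en-1-one, via cis-silylvinyllithium 11 (not isolated), via lithium alkoxide 12 (not isolated), via silyloxy vinyllithium 13 (not isolated)
Conditions: n-BuLi, THF, −78 °C; add 7, −78 °C; HMPA, −78 to −20 °C; aq NH4Cl
Reagents that add atoms: none
Why: Proposed new method: tin–lithium exchange gives the cis-silylvinyllithium 11, which should add 1,2 to the ketone of the non-enolisable keto ester 7 (bond C2–C3); HMPA then promotes a [1,4] shift of silicon from carbon to the alkoxide oxygen (Brook rearrangement), so that the carbanion reappears on the other alkene carbon in 13 and acylates the ester carbonyl with loss of the auxiliary alkoxide (bond C4–C5). The closest known reaction types are the Brook-rearrangement-mediated [3+2] annulation of acylsilanes with ketone enolates, the base-induced 1,4-silyl migration of cis-γ-silyl allylic alkoxides and the Parham-type acylation of an organolithium by an ester in the same molecule; their union on a keto ester whose central carbon is blocked as a ketene dithioacetal is new. The five-membered ring closes in the 5-exo-trig mode at the ester carbonyl. The one new stereocentre, C2, is fixed in the 1,2-addition: attack on the Re face of the ketone gives the (R) configuration, and the appropriate enantiomer of the 8-phenylmenthyl ester is relied on to shield the Si face. The step needs 1,2- instead of conjugate addition (hard organolithium at −78 °C, the known behaviour of α-oxo ketene dithioacetals), retention of the Z geometry (only the cis isomer can shift silicon and close the ring; vinyllithiums hold their configuration at −78 °C) and silyl migration before any proton source is present. The alkoxide 12 cannot fragment by retro-aldol because C1 is sp2, and after the shift the tertiary oxygen already carries its trimethylsilyl group.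

Step 6
Reactants: 14 (4R)-5-[bis(methylsulfanyl)methylidene]-4-hexadecyl-4-[(trimethylsilyl)oxy]cyclopent-2-en-1-one
Product: 15 methyl (1R,2R)-2-hexadecyl-2-hydroxy-5-oxocyclopent-3-ene-1-carboxylate
Conditions: HgCl2 (2.2 equiv), MeOH containing 5% H2O, 0 °C to rt
Reagents that add atoms: methanol, CO; water, O
Why: thiophile-assisted solvolysis of the ketene dithioacetal should unveil the methyl ester while the HCl set free cleaves the tertiary silyl ether, and C1, protonated and then equilibrated through the β-keto ester enol, should settle with CO2Me trans to the hexadecyl chain and cis to the hydroxyl, which is (1R).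

Compound list

1 | heptadecanoyl chloride | CCCCCCCCCCCCCCCCC(=O)Cl | starting material
2 | 2,2-dimethyl-1,3-dioxane-4,6-dione | CC1(C)OC(=O)CC(=O)O1 | starting material
3 | 5-(1-hydroxyheptadecylidene)-2,2-dimethyl-1,3-dioxane-4,6-dione | CCCCCCCCCCCCCCCCC(O)=C1C(=O)OC(C)(C)OC1=O | intermediate
4 | 5-methyl-2-(2-phenylpropan-2-yl)cyclohexan-1-ol, 8-phenylmenthol (one enantiomer, drawn without its configuration here and in its esters 5, 7, 12, 13, F3 and F4) | CC(C)(c1ccccc1)C1CCC(C)CC1O | starting material
5 | 5-methyl-2-(2-phenylpropan-2-yl)cyclohexyl 3-oxononadecanoate | CC(C)(c1ccccc1)C1CCC(C)CC1OC(=O)CC(=O)CCCCCCCCCCCCCCCC | intermediate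
6 | carbon disulfide | S=C=S | starting material
7 | 5-methyl-2-(2-phenylpropan-2-yl)cyclohexyl 2-[bis(methylsulfanyl)methylidene]-3-oxononadecanoate | CC(C)(c1ccccc1)C1CCC(C)CC1OC(=O)C(=C(SC)SC)C(=O)CCCCCCCCCCCCCCCC | intermediate
8 | acetylene | C#C | starting material
9 | trimethyl(tributylstannyl)silane | CCCC[Sn](CCCC)(CCCC)[Si](C)(C)C | starting material
10 | tributyl[(Z)-2-(trimethylsilyl)ethenyl]stannane | CCCC[Sn](CCCC)(CCCC)/C=C\[Si](C)(C)C | intermediate
11 | [(Z)-2-(trimethylsilyl)ethenyl]lithium | [Li]/C=C\[Si](C)(C)C | intermediate
12 | lithium salt of 5-methyl-2-(2-phenylpropan-2-yl)cyclohexyl (3R)-2-[bis(methylsulfanyl)methylidene]-3-oxido-3-[(Z)-2-(trimethylsilyl)ethenyl]nonadecanoate | CC(C)(c1ccccc1)C1CCC(C)CC1OC(=O)C(=C(SC)SC)[C@@]([O-])(CCCCCCCCCCCCCCCC)/C=C\[Si](C)(C)C.[Li+] | intermediate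
13 | 5-methyl-2-(2-phenylpropan-2-yl)cyclohexyl (3R)-2-[bis(methylsulfanyl)methylidene]-3-[(Z)-2-lithioethenyl]-3-[(trimethylsilyl)oxy]nonadecanoate | CC(C)(c1ccccc1)C1CCC(C)CC1OC(=O)C(=C(SC)SC)[C@@](O[Si](C)(C)C)(CCCCCCCCCCCCCCCC)/C=C\[Li] | intermediate
14 | (4R)-5-[bis(methylsulfanyl)methylidene]-4-hexadecyl-4-[(trimethylsilyl)oxy]cyclopent-2-en-1-one | CCCCCCCCCCCCCCCC[C@@]1(O[Si](C)(C)C)C=CC(=O)C1=C(SC)SC | intermediate
15 | methyl (1R,2R)-2-hexadecyl-2-hydroxy-5-oxocyclopent-3-ene-1-carboxylate | CCCCCCCCCCCCCCCC[C@@]1(O)C=CC(=O)[C@@H]1C(=O)OC | target

Total step count: 6. Longest linear sequence: 5 (steps 1, 2, 3, 5, 6); step 4 is the convergent branch.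

Steps most likely to fail

Step 5 (Proposed new method). The silyl migration may not outrun simple protonation of the alkoxide under lithium/HMPA. The organolithium may attack the dithioacetal carbon or enolise the ketone instead of adding 1,2. Facial selectivity in the addition may be poor, and it cannot be corrected because the auxiliary leaves in the same flask. The fallback uses known chemistry and separates the relay into discrete operations with tin in place of silicon. It sets out from 7 and 8. Acetylene 8 is distannylated with hexabutyldistannane and Pd(PPh3)4 to (Z)-1,2-bis(tributylstannyl)ethene F1. One tin–lithium exchange (n-BuLi, THF, −78 °C) gives [(Z)-2-(tributylstannyl)ethenyl]lithium F2, which adds 1,2 to 7 to give the lithium alkoxide F3. Quenching in the flask with Me3SiCl gives the silyl ether vinylstannane F4, which is isolated. Because the auxiliary is still attached, the two C3 epimers are diastereomers and can be separated by chromatography. A second tin–lithium exchange on F4 (n-BuLi, THF, −78 °C) generates 13 directly, which should close to 14 by the same intramolecular acylation. The fallback comes back to the route at 13.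

Step 6. The acid set free may promote loss of the tertiary hydroxyl (dehydration to a cyclopentadienone that dimerises). The solvolysis may stall at the S-methyl thioester, and the β-hydroxy ketone may open by retro-aldol once C1 is sp3. The fallback sets out from 14 and exchanges sulfur for oxygen under base, where retro-aldol is impossible because C1 is still sp2. NaOMe in MeOH (0 °C to rt) should replace both methylsulfanyl groups by addition–elimination and cleave the silyl ether, giving (4R)-5-(dimethoxymethylidene)-4-hexadecyl-4-hydroxycyclopent-2-en-1-one F5. Buffered hydrolysis of this ketene acetal (oxalic acid, wet THF, 0 °C) then gives the methyl ester. The fallback comes back at 15.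

Step 4. The silicon–tin reagent may disproportionate at palladium to distannane and disilane, and the Z adduct may isomerise on prolonged heating; either lowers the geometric purity on which step 5 depends. The fallback sets out from 8 and introduces the two metals one after the other. Acetylene 8 is distannylated to (Z)-1,2-bis(tributylstannyl)ethene F1 as above. One tin–lithium exchange (n-BuLi, THF, −78 °C) gives [(Z)-2-(tributylstannyl)ethenyl]lithium F2, and quenching F2 with Me3SiCl gives 10 with retention of geometry. The fallback comes back at 10.

Further compounds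

F1 | step 5 | (Z)-1,2-bis(tributylstannyl)ethene | CCCC[Sn](CCCC)(CCCC)/C=C\[Sn](CCCC)(CCCC)CCCC
F2 | step 5 | [(Z)-2-(tributylstannyl)ethenyl]lithium | [Li]/C=C\[Sn](CCCC)(CCCC)CCCC
F3 | step 5 | lithium salt of 5-methyl-2-(2-phenylpropan-2-yl)cyclohexyl (3R)-2-[bis(methylsulfanyl)methylidene]-3-oxido-3-[(Z)-2-(tributylstannyl)ethenyl]nonadecanoate | CC(C)(c1ccccc1)C1CCC(C)CC1OC(=O)C(=C(SC)SC)[C@@]([O-])(CCCCCCCCCCCCCCCC)/C=C\[Sn](CCCC)(CCCC)CCCC.[Li+]
F4 | step 5 | 5-methyl-2-(2-phenylpropan-2-yl)cyclohexyl (3R)-2-[bis(methylsulfanyl)methylidene]-3-[(Z)-2-(tributylstannyl)ethenyl]-3-[(trimethylsilyl)oxy]nonadecanoate | CC(C)(c1ccccc1)C1CCC(C)CC1OC(=O)C(=C(SC)SC)[C@@](O[Si](C)(C)C)(CCCCCCCCCCCCCCCC)/C=C\[Sn](CCCC)(CCCC)CCCC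
F5 | step 6 | (4R)-5-(dimethoxymethylidene)-4-hexadecyl-4-hydroxycyclopent-2-en-1-one | CCCCCCCCCCCCCCCC[C@@]1(O)C=CC(=O)C1=C(OC)OC
F0 | step 4 | none | none
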